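In the closed, stirred vessel of the maple run, the last interval added 3.45% of the final E. I compared the runs by their readings at 120 min, the time asked of the elm run, and called the share of the G charged that stands as E then the yield.

| flask | G | Z | time |
|---|---|---|---|
| maple | 0.400 M | 0.400 M |  |
| larch | 0.240 M | 0.240 M |  |
| birch | 0.600 M | 0.400 M |  |
| oak | 0.400 M | 0.800 M |  |
| elm | 2.00 M | 2.00 M | 120 min |

- maple run (time / min: [E] / M): 4.3: 0.0127; 13: 0.0276; 25: 0.0450; 40: 0.0611; 57: 0.0690; 76: 0.0767; 97: 0.0811; 120: 0.0840
- larch run (time / min: [E] / M): 4.3: 0.0022; 13: 0.0117; 25: 0.0183; 40: 0.0249; 57: 0.0303; 76: 0.0316; 97: 0.0357; 120: 0.0377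
- birch run (time / min: [E] / M): 4.3: 0.0156; 13: 0.0413; 25: 0.0672; 40: 0.0842; 57: 0.0998; 76: 0.1104; 97: 0.1134; 120: 0.1190
- oak run (time / min: [E] / M): 4.3: 0.0199; 13: 0.0499; 25: 0.0755; 40: 0.0943; 57: 0.1062; 76: 0.1115; 97: 0.1157; 120: 0.1206

(readings scatter by 0.001 M)

- reaction order in [G] at the outset, round the charge of the maple run, defined at two percent of the G turned into E (one fixed amount of E, the same in the runs compared)
- reaction order in [Z] at the outset, round the charge of the maple run, defined at two percent of the G turned into E
- E in the elm run at 120 min, as a share of the G charged

- Overall: G + Z -> E.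
- Constant volume, constant temperature.
- "The second partner" is Z.
- An order is taken over about fifteen percent of the charge, up and down.

Which charge moves the yield? The maple run gave 21.0%, and the birch run, with more G than maple but the same Z, gave 19.8%, so the added G did not raise it. The larch run, with less Z than maple and less G too, gave a lower yield, 15.7%.

So I followed one molecule of G, assuming that at each moment it either meets Z, at a rate that grows with the Z charge, or leaves by a route that needs no Z. Its odds are then the Z charge against a fixed charge c, and the yield is a ceiling times Z/(Z + c).

How large is c? The maple and larch yields put it at 0.409 M and the ceiling at 42.5%. I call c the even charge, the Z charge at which the yield stands at half its ceiling. Two readings set these two constants, so they test nothing yet.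

What then of the elm run? Its Z charge of 2.00 M is 4.89 times the even charge, so I committed to a yield of 35.2% at 120 min, and I reckoned no orders.

The forecast gave orders of 1 (0.85 to 1.1) in G and 0.8 (0.6 to 0.95) in Z, and for elm, which it held “should be at equilibrium”, 42% (33% to 50%), higher than mine.

The elm run gave 36.1% at 120 min, against my 35.2%, with orders of 1.1 in G and 1.1 in Z.

G + Z ⇌ E (0.01752 M⁻¹ min⁻¹, 0.001152 min⁻¹); 2 Z → Oz (0.02184 M⁻¹ min⁻¹); G → Ez (0.009240 min⁻¹) Among the steps, G goes to Ez without Z, with the constant 0.00924 min⁻¹. The oak run, which I had not used, has a Z charge of 0.800 M; with the even charge of 0.409 M and the ceiling of 42.5%, that gives a yield of 28.1%, and its reading at 120 min was 30.1%.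

(The data were generated by integration from invented constants.)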